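**Retrosynthetic overview**
1. Target 35 comes from bis-silyl macrolide 31 by late acylation: O8 (TBS) to the methacrylate, then O9 (TIPS) to the acetate.
2. 31 comes from bromo-enal 29 by a CrCl2-mediated intramolecular Barbier allylation (C6–C7) with lactonisation; the ten-membered carbocycle and the α-methylene-γ-lactone form last and together.
3. 29 comes from furan-3(2H)-one 19 (second ring), made by gold-catalysed cyclisation of the α′-hydroxy ynone from acetylide 15 and lactone 12; the allyl bromide is built on the C7 aldehyde by vinylalumination.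
4. Lactone 12 comes from face-selective dihydroxylation of (R)-butenolide 9 (first ring, by ring-closing metathesis of methacrylate 8, which a lipase installs).
5. 8 comes from (R)-allylic alcohol 6, made by Sharpless epoxidation of the achiral (E)-allylic alcohol 3 derived from but-2-yne-1,4-diol.

Assumption: late intermediates carry germacranolide numbering (C6 lactone carbinol, C7, C8 methacrylate carbon, C9 acetate carbon, C10 quaternary furanone carbon); the target SMILES reads as 6R,7S,8S,9S,10S with a 4Z alkene.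

**Route**

Step 1
Reactants: 1 but-2-yne-1,4-diol
Product: 2 4-[(4-methoxybenzyl)oxy]but-2-yn-1-ol
Conditions: NaH (1.0 equiv), PMBCl (1.0 equiv), Bu4NI (cat.), THF/DMF, 0 °C → rt, 3 equiv of 1
Reagents that add atoms: 4-methoxybenzyl chloride COc1ccc(CCl)cc1
Why: Williamson etherification of the mono-alkoxide; the excess of the symmetric diol suppresses the bis-ether.

Step 2
Reactants: 2 mono-PMB butynediol
Product: 3 (2E)-4-[(4-methoxybenzyl)oxy]but-2-en-1-ol
Conditions: LiAlH4, THF, 0 °C → rt; aqueous work-up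
Reagents that add atoms: none
Why: Hydroxyl-directed trans-hydroalumination of the propargylic alcohol gives only the E-allylic alcohol.

Step 3
Reactants: 3 (E)-allylic alcohol
Product: 4 [(2S,3S)-3-{[(4-methoxybenzyl)oxy]methyl}oxiran-2-yl]methanol
Conditions: Ti(OiPr)4 (10 mol %), L-(+)-diethyl tartrate (12 mol %), t-BuOOH, 4 Å molecular sieves, CH2Cl2, −20 °C
Reagents that add atoms: tert-butyl hydroperoxide CC(C)(C)OO
Why: Catalytic Sharpless asymmetric epoxidation; the L-(+)-tartrate complex delivers oxygen to the face that gives the (2S,3S)-epoxide (typically ≥ 94 % ee), which fixes the carbon that becomes C8.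

Step 4
Reactants: 4 epoxy alcohol
Product: 5 (2R,3S)-2-(iodomethyl)-3-{[(4-methoxybenzyl)oxy]methyl}oxirane
Conditions: I2, PPh3, imidazole, THF, 0 °C
Reagents that add atoms: iodine II
Why: Appel-type (Garegg–Samuelsson) iodination of the primary alcohol under buffered conditions leaves the epoxide untouched.

Step 5
Reactants: 5 epoxy iodide
Product: 6 (2R)-1-[(4-methoxybenzyl)oxy]but-3-en-2-ol
Conditions: Zn dust, EtOH, reflux; dilute aq. HCl work-up
Reagents that add atoms: none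
Why: Zinc insertion into the carbon–iodine bond and β-elimination (reductive epoxide opening) gives the secondary allylic alcohol; the C–O stereocentre is not involved.

Step 6
Reactants: 6 (R)-allylic alcohol; 7 vinyl methacrylate
Product: 8 (2R)-1-[(4-methoxybenzyl)oxy]but-3-en-2-yl 2-methylprop-2-enoate
Conditions: immobilised Candida antarctica lipase B, 7 (3 equiv), BHT (trace), MTBE, 35 °C
Reagents that add atoms: none
Why: Lipase (serine hydrolase, EC 3.1.1.3) transesterification with an enol ester; the enzyme should acylate only the (R)-alcohol (Kazlauskas rule: CH2OPMB large, vinyl medium), so it both installs the metathesis partner and raises the ester to > 99 % ee.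

Step 7
Reactants: 8 allylic methacrylate
Product: 9 (5R)-5-{[(4-methoxybenzyl)oxy]methyl}-3-methylfuran-2(5H)-one
Conditions: second-generation Grubbs catalyst RuCl2(=CHPh)(PCy3)(H2IMes) (5 mol %), CH2Cl2 (0.01 M), 40 °C
Reagents that add atoms: none
Why: Ring-closing metathesis of an allyl methacrylate gives the α-methyl butenolide with loss of ethene; the neutral conditions avoid epimerisation of the acidic γ-position.

Step 8
Reactants: 9 butenolide
Product: 10 (3S,4S,5S)-3,4-dihydroxy-5-{[(4-methoxybenzyl)oxy]methyl}-3-methyloxolan-2-one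
Conditions: K2OsO4·2H2O (2 mol %), N-methylmorpholine N-oxide, citric acid, t-BuOH/H2O 1:1, rt
Reagents that add atoms: N-methylmorpholine N-oxide C[N+]1([O-])CCOCC1; water O
Why: Upjohn-type syn-dihydroxylation occurs on the butenolide face anti to the CH2OPMB group and so sets C9 and C10 (2-C-methyl-L-ribonolactone pattern).

Step 9
Reactants: 10 diol lactone
Product: 11 (3S,4S,5S)-3-hydroxy-5-{[(4-methoxybenzyl)oxy]methyl}-3-methyl-4-[(triisopropylsilyl)oxy]oxolan-2-one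
Conditions: TIPSOTf (1.2 equiv), 2,6-lutidine, CH2Cl2, −78 → 0 °C
Reagents that add atoms: triisopropylsilyl triflate CC(C)[Si](C(C)C)(C(C)C)OS(=O)(=O)C(F)(F)F
Why: Silyl ether formation is selective for the secondary hydroxyl over the hindered tertiary α-hydroxyl.

Step 10
Reactants: 11 mono-TIPS lactone
Product: 12 (3S,4S,5S)-5-{[(4-methoxybenzyl)oxy]methyl}-3-methyl-4-[(triisopropylsilyl)oxy]-3-[(trimethylsilyl)oxy]oxolan-2-one
Conditions: TMSOTf, 2,6-lutidine, CH2Cl2, −78 °C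
Reagents that add atoms: trimethylsilyl triflate C[Si](C)(C)OS(=O)(=O)C(F)(F)F
Why: A temporary TMS ether removes the only acidic proton, so the acetylide in step 12 is used for addition and not for deprotonation.

Step 11
Reactants: 13 (2Z)-3-methylpent-2-en-4-yn-1-ol
Product: 14 tert-butyldimethyl{[(2Z)-3-methylpent-2-en-4-yn-1-yl]oxy}silane
Conditions: TBSCl, imidazole, CH2Cl2, 0 °C → rt
Reagents that add atoms: tert-butyldimethylsilyl chloride CC(C)(C)[Si](C)(C)Cl
Why: Standard silylation of the primary alcohol; the Z-enyne already holds C2–C6 and C15 with the required alkene geometry.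

Step 12
Reactants: 12 silylated lactone; 14 enyne silyl ether
Product: 17 (3S,4S,5S)-2-{(3Z)-5-[(tert-butyldimethylsilyl)oxy]-3-methylpent-3-en-1-yn-1-yl}-5-{[(4-methoxybenzyl)oxy]methyl}-3-methyl-4-[(triisopropylsilyl)oxy]oxolane-2,3-diol (anomers), via lithium acetylide 15 (not isolated), via silylated lactol 16 (not isolated)
Conditions: 14 (1.3 equiv), n-BuLi, THF, −78 °C; 12, −78 °C; AcOH quench; then 1 M aq. citric acid, THF, 0 °C
Reagents that add atoms: none
Why: 1,2-Addition of the acetylide to the lactone stops at the tetrahedral lactolate at −78 °C (single addition, C1–C2 bond), and mild aqueous acid then removes only the tertiary TMS ether.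

Step 13
Reactants: 17 lactol
Product: 19 (2S)-5-{(2Z)-4-[(tert-butyldimethylsilyl)oxy]but-2-en-2-yl}-2-{(1S,2S)-2-hydroxy-3-[(4-methoxybenzyl)oxy]-1-[(triisopropylsilyl)oxy]propyl}-2-methylfuran-3(2H)-one, via open-chain ynone 18 (not isolated)
Conditions: [(4-CF3C6H4)3P]AuCl (5 mol %), AgOTf (5 mol %), toluene, rt
Reagents that add atoms: none
Why: Gold-catalysed 5-endo-dig hydroalkoxylation of the α′-hydroxy ynone (in equilibrium with the lactol) by the tertiary C10 hydroxyl gives the furan-3(2H)-one, drains the lactol and frees the C8 hydroxyl; C10 keeps its configuration.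

Step 14
Reactants: 19 furanone alcohol
Product: 20 the C8 tert-butyldimethylsilyl ether of 19 (8S,9S,10S)
Conditions: TBSOTf, 2,6-lutidine, CH2Cl2, −78 → 0 °C
Reagents that add atoms: tert-butyldimethylsilyl triflate CC(C)(C)[Si](C)(C)OS(=O)(=O)C(F)(F)F
Why: Silyl triflate silylation of the hindered secondary alcohol; a silyl ether (a poor leaving group) is chosen at C8 so that the later allylchromium cannot undergo 1,4-elimination.

Step 15
Reactants: 20 fully protected furanone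
Product: 21 (2S)-5-{(2Z)-4-[(tert-butyldimethylsilyl)oxy]but-2-en-2-yl}-2-{(1S,2S)-2-[(tert-butyldimethylsilyl)oxy]-3-hydroxy-1-[(triisopropylsilyl)oxy]propyl}-2-methylfuran-3(2H)-one
Conditions: DDQ (1.3 equiv), CH2Cl2/pH 7 buffer (Na2HPO4/NaH2PO4) 10:1, 0 °C
Reagents that add atoms: none
Why: Oxidative cleavage of the PMB ether frees only the C7 hydroxyl; the silyl ethers and the dienyl furanone are inert.

Step 16
Reactants: 21 primary alcohol
Product: 22 (2R,3S)-2-[(tert-butyldimethylsilyl)oxy]-3-[(2S)-5-{(2Z)-4-[(tert-butyldimethylsilyl)oxy]but-2-en-2-yl}-2-methyl-3-oxo-2,3-dihydrofuran-2-yl]-3-[(triisopropylsilyl)oxy]propanal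
Conditions: Dess–Martin periodinane, NaHCO3, CH2Cl2, 0 °C → rt
Reagents that add atoms: none
Why: Buffered Dess–Martin oxidation gives the α-silyloxy aldehyde without epimerising C8 (the descriptor changes only by priority).

Step 17
Reactants: 22 aldehyde; 23 methyl propiolate
Product: 25 methyl (4S,5S)-4-[(tert-butyldimethylsilyl)oxy]-5-[(2S)-5-{(2Z)-4-[(tert-butyldimethylsilyl)oxy]but-2-en-2-yl}-2-methyl-3-oxo-2,3-dihydrofuran-2-yl]-3-hydroxy-2-methylidene-5-[(triisopropylsilyl)oxy]pentanoate (C7 epimers), via vinylalane 24 (not isolated)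
Conditions: i-Bu2AlH, N-methylmorpholine N-oxide, THF, 0 °C; 23, 30 min; then 22, 0 °C → rt; aq. potassium sodium tartrate work-up
Reagents that add atoms: none
Why: Vinylalumination (aluminium-mediated Baylis–Hillman-type reaction): the α-aluminoacrylate from hydroalumination of the propiolate adds only to the aldehyde under non-basic conditions, so C8 is not epimerised and the new C7 carbinol configuration is irrelevant.

Step 18
Reactants: 25 allylic alcohol
Product: 27 methyl (2Z,4S,5S)-2-(bromomethyl)-4-[(tert-butyldimethylsilyl)oxy]-5-[(2S)-5-{(2Z)-4-[(tert-butyldimethylsilyl)oxy]but-2-en-2-yl}-2-methyl-3-oxo-2,3-dihydrofuran-2-yl]-5-[(triisopropylsilyl)oxy]pent-2-enoate, via allylic mesylate 26 (not isolated)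
Conditions: MsCl, Et3N, CH2Cl2, −30 °C, aqueous work-up; then LiBr, acetone, 0 °C → rt
Reagents that add atoms: lithium bromide [Li+].[Br-]
Why: SN2′ displacement of the mesylate by bromide gives the thermodynamically preferred (Z)-2-(bromomethyl)enoate, and both C7 epimers converge.

Step 19
Reactants: 27 allylic bromide
Product: 28 the C6 primary allylic alcohol of 27 (8S,9S,10S)
Conditions: CSA (0.2 equiv), MeOH/CH2Cl2 1:1, 0 °C
Reagents that add atoms: none
Why: Acid-catalysed methanolysis removes the unhindered primary allylic TBS ether much faster than the hindered secondary TBS and TIPS ethers.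

Step 20
Reactants: 28 allylic alcohol
Product: 29 the (Z)-enal (C6 aldehyde) of 28 (8S,9S,10S)
Conditions: MnO2 (activated, 20 equiv), CH2Cl2, rt
Reagents that add atoms: none
Why: Neutral MnO2 allylic oxidation gives the (Z)-enal without Z/E isomerisation; it is used at once.

Step 21
Reactants: 29 bromo-enal
Product: 31 (6R,7S,8S,9S,10S)-8-[(tert-butyldimethylsilyl)oxy]-1-oxo-9-[(triisopropylsilyl)oxy]-3,10-epoxygermacra-2,4(Z),11(13)-trien-12,6-olide, via hydroxy ester 30 (not isolated)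
Conditions: CrCl2 (8 equiv), THF, rt, slow addition of 29 (final 2 mM); aq. NH4Cl work-up; then p-TsOH·H2O (cat.), CH2Cl2, rt
Reagents that add atoms: none
Why: Intramolecular Nozaki–Hiyama-type Barbier allylation followed by lactonisation: the allylchromium adds to the aldehyde through a chair transition state (6,7-anti, hence trans-lactone) on the alkene face set by allylic 1,3-strain at C8 (H eclipsing, C9 anti), which should give 6R,7S; the vinylogous-ester carbonyl of the furanone is inert to the reagent.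

Step 22
Reactants: 31 bis-silyl macrolide
Product: 32 (6R,7R,8S,9S,10S)-8-hydroxy-1-oxo-9-[(triisopropylsilyl)oxy]-3,10-epoxygermacra-2,4(Z),11(13)-trien-12,6-olide (C7 descriptor changes by priority only)
Conditions: HF·pyridine, pyridine, THF, 0 °C → rt
Reagents that add atoms: none
Why: Fluoride-mediated desilylation cleaves the TBS ether at C8 selectively, the TIPS ether at the neopentylic C9 position being far slower.

Step 23
Reactants: 32 C8 alcohol
Product: 33 (6R,7S,8S,9S,10S)-8-(methacryloyloxy)-1-oxo-9-[(triisopropylsilyl)oxy]-3,10-epoxygermacra-2,4(Z),11(13)-trien-12,6-olide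
Conditions: methacrylic anhydride, DMAP, Et3N, CH2Cl2, 0 °C → rt
Reagents that add atoms: methacrylic anhydride C=C(C)C(=O)OC(=O)C(C)=C
Why: DMAP-catalysed acylation of the only free hydroxyl; with O9 still silylated no acyl migration is possible.

Step 24
Reactants: 33 methacrylate
Product: 34 (6R,7S,8S,9S,10S)-9-hydroxy-8-(methacryloyloxy)-1-oxo-3,10-epoxygermacra-2,4(Z),11(13)-trien-12,6-olide
Conditions: HF·pyridine, MeCN, rt → 40 °C
Reagents that add atoms: none
Why: Acidic fluoride removes the TIPS ether without base, so the α-methylene lactone, the dienone and the ester are untouched and acyl migration is not promoted.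

Step 25
Reactants: 34 C9 alcohol
Product: 35 (6R,7S,8S,9S,10S)-9-acetoxy-8-(methacryloyloxy)-1-oxo-3,10-epoxygermacra-2,4(Z),11(13)-trien-12,6-olide (target)
Conditions: Ac2O, pyridine, DMAP (cat.), CH2Cl2, 0 °C → rt
Reagents that add atoms: acetic anhydride CC(=O)OC(C)=O
Why: Standard acetylation of the last free hydroxyl, fast enough to outrun migration of the neighbouring methacrylate.

**Compound list**
1 | but-2-yne-1,4-diol | OCC#CCO | starting material
2 | 4-[(4-methoxybenzyl)oxy]but-2-yn-1-ol | COc1ccc(COCC#CCO)cc1 | intermediate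
3 | (2E)-4-[(4-methoxybenzyl)oxy]but-2-en-1-ol | COc1ccc(COC/C=C/CO)cc1 | intermediate
4 | [(2S,3S)-3-{[(4-methoxybenzyl)oxy]methyl}oxiran-2-yl]methanol | OC[C@@H]1O[C@H]1COCc1ccc(OC)cc1 | intermediate
5 | (2R,3S)-2-(iodomethyl)-3-{[(4-methoxybenzyl)oxy]methyl}oxirane | IC[C@@H]1O[C@H]1COCc1ccc(OC)cc1 | intermediate
6 | (2R)-1-[(4-methoxybenzyl)oxy]but-3-en-2-ol | C=C[C@@H](O)COCc1ccc(OC)cc1 | intermediate
7 | vinyl methacrylate (ethenyl 2-methylprop-2-enoate) | C=COC(=O)C(C)=C | starting material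
8 | (2R)-1-[(4-methoxybenzyl)oxy]but-3-en-2-yl 2-methylprop-2-enoate | C=C[C@@H](OC(=O)C(C)=C)COCc1ccc(OC)cc1 | intermediate
9 | (5R)-5-{[(4-methoxybenzyl)oxy]methyl}-3-methylfuran-2(5H)-one | CC1=C[C@H](COCc2ccc(OC)cc2)OC1=O | intermediate
10 | (3S,4S,5S)-3,4-dihydroxy-5-{[(4-methoxybenzyl)oxy]methyl}-3-methyloxolan-2-one | O=C1O[C@@H](COCc2ccc(OC)cc2)[C@H](O)[C@]1(C)O | intermediate
11 | (3S,4S,5S)-3-hydroxy-5-{[(4-methoxybenzyl)oxy]methyl}-3-methyl-4-[(triisopropylsilyl)oxy]oxolan-2-one | O=C1O[C@@H](COCc2ccc(OC)cc2)[C@H](O[Si](C(C)C)(C(C)C)C(C)C)[C@]1(C)O | intermediate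
12 | (3S,4S,5S)-5-{[(4-methoxybenzyl)oxy]methyl}-3-methyl-4-[(triisopropylsilyl)oxy]-3-[(trimethylsilyl)oxy]oxolan-2-one | O=C1O[C@@H](COCc2ccc(OC)cc2)[C@H](O[Si](C(C)C)(C(C)C)C(C)C)[C@]1(C)O[Si](C)(C)C | intermediate
13 | (2Z)-3-methylpent-2-en-4-yn-1-ol | C#C/C(C)=C\CO | starting material
14 | tert-butyldimethyl{[(2Z)-3-methylpent-2-en-4-yn-1-yl]oxy}silane | C#C/C(C)=C\CO[Si](C)(C)C(C)(C)C | intermediate
15 | {(3Z)-5-[(tert-butyldimethylsilyl)oxy]-3-methylpent-3-en-1-yn-1-yl}lithium | [Li]C#C/C(C)=C\CO[Si](C)(C)C(C)(C)C | intermediate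
16 | (3S,4S,5S)-2-{(3Z)-5-[(tert-butyldimethylsilyl)oxy]-3-methylpent-3-en-1-yn-1-yl}-5-{[(4-methoxybenzyl)oxy]methyl}-3-methyl-4-[(triisopropylsilyl)oxy]-3-[(trimethylsilyl)oxy]oxolan-2-ol (anomers) | OC1(C#C/C(C)=C\CO[Si](C)(C)C(C)(C)C)O[C@@H](COCc2ccc(OC)cc2)[C@H](O[Si](C(C)C)(C(C)C)C(C)C)[C@]1(C)O[Si](C)(C)C | intermediate
17 | (3S,4S,5S)-2-{(3Z)-5-[(tert-butyldimethylsilyl)oxy]-3-methylpent-3-en-1-yn-1-yl}-5-{[(4-methoxybenzyl)oxy]methyl}-3-methyl-4-[(triisopropylsilyl)oxy]oxolane-2,3-diol (anomers) | OC1(C#C/C(C)=C\CO[Si](C)(C)C(C)(C)C)O[C@@H](COCc2ccc(OC)cc2)[C@H](O[Si](C(C)C)(C(C)C)C(C)C)[C@]1(C)O | intermediate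
18 | (2Z,7S,8S,9S)-1-[(tert-butyldimethylsilyl)oxy]-7,9-dihydroxy-10-[(4-methoxybenzyl)oxy]-3,7-dimethyl-8-[(triisopropylsilyl)oxy]dec-2-en-4-yn-6-one | COc1ccc(COC[C@H](O)[C@H](O[Si](C(C)C)(C(C)C)C(C)C)[C@](C)(O)C(=O)C#C/C(C)=C\CO[Si](C)(C)C(C)(C)C)cc1 | intermediate
19 | (2S)-5-{(2Z)-4-[(tert-butyldimethylsilyl)oxy]but-2-en-2-yl}-2-{(1S,2S)-2-hydroxy-3-[(4-methoxybenzyl)oxy]-1-[(triisopropylsilyl)oxy]propyl}-2-methylfuran-3(2H)-one | COc1ccc(COC[C@H](O)[C@H](O[Si](C(C)C)(C(C)C)C(C)C)[C@]2(C)OC(/C(C)=C\CO[Si](C)(C)C(C)(C)C)=CC2=O)cc1 | intermediate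
20 | (2S)-5-{(2Z)-4-[(tert-butyldimethylsilyl)oxy]but-2-en-2-yl}-2-{(1S,2S)-2-[(tert-butyldimethylsilyl)oxy]-3-[(4-methoxybenzyl)oxy]-1-[(triisopropylsilyl)oxy]propyl}-2-methylfuran-3(2H)-one | COc1ccc(COC[C@H](O[Si](C)(C)C(C)(C)C)[C@H](O[Si](C(C)C)(C(C)C)C(C)C)[C@]2(C)OC(/C(C)=C\CO[Si](C)(C)C(C)(C)C)=CC2=O)cc1 | intermediate
21 | (2S)-5-{(2Z)-4-[(tert-butyldimethylsilyl)oxy]but-2-en-2-yl}-2-{(1S,2S)-2-[(tert-butyldimethylsilyl)oxy]-3-hydroxy-1-[(triisopropylsilyl)oxy]propyl}-2-methylfuran-3(2H)-one | OC[C@H](O[Si](C)(C)C(C)(C)C)[C@H](O[Si](C(C)C)(C(C)C)C(C)C)[C@]1(C)OC(/C(C)=C\CO[Si](C)(C)C(C)(C)C)=CC1=O | intermediate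
22 | (2R,3S)-2-[(tert-butyldimethylsilyl)oxy]-3-[(2S)-5-{(2Z)-4-[(tert-butyldimethylsilyl)oxy]but-2-en-2-yl}-2-methyl-3-oxo-2,3-dihydrofuran-2-yl]-3-[(triisopropylsilyl)oxy]propanal | O=C[C@H](O[Si](C)(C)C(C)(C)C)[C@H](O[Si](C(C)C)(C(C)C)C(C)C)[C@]1(C)OC(/C(C)=C\CO[Si](C)(C)C(C)(C)C)=CC1=O | intermediate
23 | methyl propiolate (methyl prop-2-ynoate) | C#CC(=O)OC | starting material
24 | methyl 2-[bis(2-methylpropyl)alumanyl]prop-2-enoate | C=C([Al](CC(C)C)CC(C)C)C(=O)OC | intermediate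
25 | methyl (4S,5S)-4-[(tert-butyldimethylsilyl)oxy]-5-[(2S)-5-{(2Z)-4-[(tert-butyldimethylsilyl)oxy]but-2-en-2-yl}-2-methyl-3-oxo-2,3-dihydrofuran-2-yl]-3-hydroxy-2-methylidene-5-[(triisopropylsilyl)oxy]pentanoate (C3 epimers) | COC(=O)C(=C)C(O)[C@H](O[Si](C)(C)C(C)(C)C)[C@H](O[Si](C(C)C)(C(C)C)C(C)C)[C@]1(C)OC(/C(C)=C\CO[Si](C)(C)C(C)(C)C)=CC1=O | intermediate
26 | the C3 methanesulfonate of 25 (C3 epimers; other centres unchanged) | COC(=O)C(=C)C(OS(C)(=O)=O)[C@H](O[Si](C)(C)C(C)(C)C)[C@H](O[Si](C(C)C)(C(C)C)C(C)C)[C@]1(C)OC(/C(C)=C\CO[Si](C)(C)C(C)(C)C)=CC1=O | intermediate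
27 | methyl (2Z,4S,5S)-2-(bromomethyl)-4-[(tert-butyldimethylsilyl)oxy]-5-[(2S)-5-{(2Z)-4-[(tert-butyldimethylsilyl)oxy]but-2-en-2-yl}-2-methyl-3-oxo-2,3-dihydrofuran-2-yl]-5-[(triisopropylsilyl)oxy]pent-2-enoate | BrC/C(C(=O)OC)=C\[C@H](O[Si](C)(C)C(C)(C)C)[C@H](O[Si](C(C)C)(C(C)C)C(C)C)[C@]1(C)OC(/C(C)=C\CO[Si](C)(C)C(C)(C)C)=CC1=O | intermediate
28 | methyl (2Z,4S,5S)-2-(bromomethyl)-4-[(tert-butyldimethylsilyl)oxy]-5-{(2S)-5-[(2Z)-4-hydroxybut-2-en-2-yl]-2-methyl-3-oxo-2,3-dihydrofuran-2-yl}-5-[(triisopropylsilyl)oxy]pent-2-enoate | BrC/C(C(=O)OC)=C\[C@H](O[Si](C)(C)C(C)(C)C)[C@H](O[Si](C(C)C)(C(C)C)C(C)C)[C@]1(C)OC(/C(C)=C\CO)=CC1=O | intermediate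
29 | methyl (2Z,4S,5S)-2-(bromomethyl)-4-[(tert-butyldimethylsilyl)oxy]-5-{(2S)-2-methyl-3-oxo-5-[(2Z)-4-oxobut-2-en-2-yl]-2,3-dihydrofuran-2-yl}-5-[(triisopropylsilyl)oxy]pent-2-enoate | BrC/C(C(=O)OC)=C\[C@H](O[Si](C)(C)C(C)(C)C)[C@H](O[Si](C(C)C)(C(C)C)C(C)C)[C@]1(C)OC(/C(C)=C\C=O)=CC1=O | intermediate
30 | methyl (6R,7S,8S,9S,10S)-8-[(tert-butyldimethylsilyl)oxy]-6-hydroxy-1-oxo-9-[(triisopropylsilyl)oxy]-3,10-epoxygermacra-2,4(Z),11(13)-trien-12-oate | CC(C)(C)[Si](C)(C)O[C@H]1[C@@H](C(=C)C(=O)OC)[C@H](O)/C=C(/C)C2=CC(=O)[C@@](C)(O2)[C@H]1O[Si](C(C)C)(C(C)C)C(C)C | intermediate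
31 | (6R,7S,8S,9S,10S)-8-[(tert-butyldimethylsilyl)oxy]-1-oxo-9-[(triisopropylsilyl)oxy]-3,10-epoxygermacra-2,4(Z),11(13)-trien-12,6-olide | CC(C)(C)[Si](C)(C)O[C@H]1[C@H]2C(=C)C(=O)O[C@@H]2/C=C(/C)C2=CC(=O)[C@@](C)(O2)[C@H]1O[Si](C(C)C)(C(C)C)C(C)C | intermediate
32 | (6R,7R,8S,9S,10S)-8-hydroxy-1-oxo-9-[(triisopropylsilyl)oxy]-3,10-epoxygermacra-2,4(Z),11(13)-trien-12,6-olide | O[C@H]1[C@H]2C(=C)C(=O)O[C@@H]2/C=C(/C)C2=CC(=O)[C@@](C)(O2)[C@H]1O[Si](C(C)C)(C(C)C)C(C)C | intermediate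
33 | (6R,7S,8S,9S,10S)-8-(methacryloyloxy)-1-oxo-9-[(triisopropylsilyl)oxy]-3,10-epoxygermacra-2,4(Z),11(13)-trien-12,6-olide | C=C(C)C(=O)O[C@H]1[C@H]2C(=C)C(=O)O[C@@H]2/C=C(/C)C2=CC(=O)[C@@](C)(O2)[C@H]1O[Si](C(C)C)(C(C)C)C(C)C | intermediate
34 | (6R,7S,8S,9S,10S)-9-hydroxy-8-(methacryloyloxy)-1-oxo-3,10-epoxygermacra-2,4(Z),11(13)-trien-12,6-olide | C=C(C)C(=O)O[C@H]1[C@H]2C(=C)C(=O)O[C@@H]2/C=C(/C)C2=CC(=O)[C@@](C)(O2)[C@H]1O | intermediate
35 | (6R,7S,8S,9S,10S)-9-acetoxy-8-(methacryloyloxy)-1-oxo-3,10-epoxygermacra-2,4(Z),11(13)-trien-12,6-olide (CNP0365569.2) | C=C(C)C(=O)O[C@H]1[C@H]2C(=C)C(=O)O[C@@H]2/C=C(/C)C2=CC(=O)[C@@](C)(O2)[C@H]1OC(C)=O | target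

**Totals and risks**
Total step count: 25. Longest linear sequence: 24 steps (steps 1–10, then 12–25; step 11 is the one-step side branch).

Most likely to fail, in this order:

First, step 21, the chromium-mediated ring closure. The ring may override the chair preference and give the syn adduct. The fallback sets out from enal 29 and corrects the stereocentre instead of re-optimising the cyclisation. The product of the ring closure is then the 6-epimeric hydroxy ester F1 (or the cis-lactone formed from it). Me3SnOH in 1,2-dichloroethane at 60 °C converts it into the 6-epimeric hydroxy acid F2. An intramolecular Mitsunobu lactonisation (PPh3, DIAD, THF, 0 °C) then displaces the activated allylic C6 hydroxyl with inversion and rejoins the route at 31.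

Second, step 17, the vinylalumination of the hindered, sensitive aldehyde. The fallback sets out from aldehyde 22 and replaces the organoaluminium addition by an aldol/selenoxide-elimination sequence. Methyl 2-(phenylselanyl)propanoate F3 (from methyl 2-bromopropanoate and PhSeNa) is deprotonated with LiN(iPr)2 in THF at −78 °C to its lithium enolate F4, which adds to 22 to give the α-seleno β-hydroxy ester F5. H2O2/pyridine in CH2Cl2 at 0 °C gives the selenoxide F6, whose syn-elimination into the methyl group (away from the carbinol) rejoins the route at 25.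

Third, step 13, the gold-catalysed furanone formation from the lactol. The fallback sets out from lactol 17 and uses conjugate addition–elimination instead of alkyne activation. Et2NH in EtOH at rt adds to the ynone form to give the enaminone F7. Aqueous AcOH/THF then lets the tertiary C10 hydroxyl replace the amine and rejoins the route at 19.

Further compounds
F1 | step 21 | methyl (6S,7S,8S,9S,10S)-8-[(tert-butyldimethylsilyl)oxy]-6-hydroxy-1-oxo-9-[(triisopropylsilyl)oxy]-3,10-epoxygermacra-2,4(Z),11(13)-trien-12-oate | CC(C)(C)[Si](C)(C)O[C@H]1[C@@H](C(=C)C(=O)OC)[C@@H](O)/C=C(/C)C2=CC(=O)[C@@](C)(O2)[C@H]1O[Si](C(C)C)(C(C)C)C(C)C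
F2 | step 21 | (6S,7S,8S,9S,10S)-8-[(tert-butyldimethylsilyl)oxy]-6-hydroxy-1-oxo-9-[(triisopropylsilyl)oxy]-3,10-epoxygermacra-2,4(Z),11(13)-trien-12-oic acid | CC(C)(C)[Si](C)(C)O[C@H]1[C@@H](C(=C)C(=O)O)[C@@H](O)/C=C(/C)C2=CC(=O)[C@@](C)(O2)[C@H]1O[Si](C(C)C)(C(C)C)C(C)C
F3 | step 17 | methyl 2-(phenylselanyl)propanoate | COC(=O)C(C)[Se]c1ccccc1
F4 | step 17 | lithium enolate of methyl 2-(phenylselanyl)propanoate | [Li]OC(OC)=C(C)[Se]c1ccccc1
F5 | step 17 | methyl (4S,5S)-4-[(tert-butyldimethylsilyl)oxy]-5-[(2S)-5-{(2Z)-4-[(tert-butyldimethylsilyl)oxy]but-2-en-2-yl}-2-methyl-3-oxo-2,3-dihydrofuran-2-yl]-3-hydroxy-2-methyl-2-(phenylselanyl)-5-[(triisopropylsilyl)oxy]pentanoate (C2/C3 epimers) | COC(=O)C(C)([Se]c1ccccc1)C(O)[C@H](O[Si](C)(C)C(C)(C)C)[C@H](O[Si](C(C)C)(C(C)C)C(C)C)[C@]1(C)OC(/C(C)=C\CO[Si](C)(C)C(C)(C)C)=CC1=O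
F6 | step 17 | the Se-oxide (selenoxide) of F5 | COC(=O)C(C)([Se](=O)c1ccccc1)C(O)[C@H](O[Si](C)(C)C(C)(C)C)[C@H](O[Si](C(C)C)(C(C)C)C(C)C)[C@]1(C)OC(/C(C)=C\CO[Si](C)(C)C(C)(C)C)=CC1=O
F7 | step 13 | (2Z,7S,8S,9S)-1-[(tert-butyldimethylsilyl)oxy]-4-(diethylamino)-7,9-dihydroxy-10-[(4-methoxybenzyl)oxy]-3,7-dimethyl-8-[(triisopropylsilyl)oxy]deca-2,4-dien-6-one (4,5-geometry not fixed) | COc1ccc(COC[C@H](O)[C@H](O[Si](C(C)C)(C(C)C)C(C)C)[C@](C)(O)C(=O)C=C(N(CC)CC)/C(C)=C\CO[Si](C)(C)C(C)(C)C)cc1
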